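**Plan** (target numbering: C1 = lactone carbonyl, C26 = CH2–O)
- Retrosynthesis: the saturated 27-membered lactone is traced to its C15=C16 olefin; the C15–C16 bond is then cut by putting SO2 back between the two carbons, giving a 28-membered sulfone lactone. That ring is cut at the acyl C1–O bond and then at the C15–S bond, leaving a C15 bromo acid (from 15-pentadecanolide) and 11-sulfanylundecan-1-ol.
- Enabling feature: C15 and C16 lie inside the unbroken (CH2)25 run of the single ring, 14 methylenes from C1 and 11 from the ring oxygen. A sulfur atom can therefore sit between them as a temporary 28th ring atom, and the ester is the only other functional group present when it is removed.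
- Forward order: the chain is joined at sulfur (C15–S), the 28-membered thia-lactone is closed at the ester, sulfur is oxidised, the ring is contracted to 27 members with formation of C15–C16, and the olefin is hydrogenated.
- Stereochemistry: the target has no stereocentre. The stereo elements that appear on the way (sulfoxide sulfur, C–Br carbon, episulfone carbons, olefin geometry) are left uncontrolled and all disappear.

Key step: step 5

Remark: bromination in step 5 can fall on either carbon next to sulfur; 9 is drawn as the 16-bromide (ring numbering), and the 18-bromide closes to the same episulfone 10.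
Remark: 11-sulfanylundecan-1-ol (3) is taken as a purchased compound.

**Step 1**
Reactants: 1 15-pentadecanolide (oxacyclohexadecan-2-one)
Product: 2 15-bromopentadecanoic acid
Conditions: HBr (33% in AcOH), conc. H2SO4 (cat.), 90 °C; aqueous work-up
Reagents that add atoms: hydrogen bromide, Br
Why: Acid-mediated alkyl–oxygen cleavage of the lactone, in which bromide attacks the primary C15 of the protonated ester (SN2), is the usual way from lactones to omega-bromo acids, and excess HBr in a medium poor in water holds the product on the bromo acid side.

**Step 2**
Reactants: 2 15-bromopentadecanoic acid; 3 11-sulfanylundecan-1-ol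
Product: 4 15-[(11-hydroxyundecyl)sulfanyl]pentadecanoic acid
Conditions: NaOH (2.2 equiv), degassed EtOH/H2O, 60 °C; then aq HCl to pH 2
Reagents that add atoms: none
Why: Thioether synthesis by SN2 alkylation of a thiolate should be selective because the thiolate of 3 is far more nucleophilic than the carboxylate of 2, the alkoxide or hydroxide, so only the C15–S bond forms, and degassing keeps the thiol from oxidising to the disulfide.

**Step 3**
Reactants: 4 15-[(11-hydroxyundecyl)sulfanyl]pentadecanoic acid
Product: 6 1-oxa-17-thiacyclooctacosan-2-one, via mixed anhydride 5 (not isolated)
Conditions: 2,4,6-trichlorobenzoyl chloride, Et3N, THF, rt; then syringe-pump addition to DMAP in toluene, 100 °C (final concentration about 1 mM)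
Reagents that add atoms: none
Why: In this Yamaguchi macrolactonisation the hindered aroyl group of 5 steers DMAP and then the C26 hydroxyl to the aliphatic carbonyl, slow addition at high dilution favours closure of the strain-free 28-membered ring over oligomers, and the thioether is inert to the acylating agent.

**Step 4**
Reactants: 6 1-oxa-17-thiacyclooctacosan-2-one
Product: 8 1-oxa-17-thiacyclooctacosan-2-one 17,17-dioxide, via sulfoxide 7 (not isolated)
Conditions: mCPBA (2.3 equiv), CH2Cl2, 0 °C → rt
Reagents that add atoms: 3-chloroperoxybenzoic acid (mCPBA), O=C(OO)c1cccc(Cl)c1
Why: Peracid oxidation of a dialkyl sulfide runs through sulfoxide 7 (racemic at sulfur, of no consequence) to the sulfone, and the lactone offers nothing that mCPBA attacks.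

**Step 5**
Reactants: 8 1-oxa-17-thiacyclooctacosan-2-one 17,17-dioxide
Product: 11 hexacos-15-en-26-olide (oxacycloheptacos-16-en-2-one; E/Z mixture), via alpha-bromo sulfone 9 (not isolated), via episulfone 10 (not isolated)
Conditions: CBr2F2 (excess), KOH/Al2O3, t-BuOH/CH2Cl2, 0 °C → rt
Reagents that add atoms: none
Why: Alumina-bound KOH reversibly deprotonates a CH2 next to the sulfonyl group, CBr2F2 transfers bromine to the carbanion to give 9, deprotonation at the other alpha carbon is followed by intramolecular displacement of bromide to episulfone 10, and 10 loses SO2 cheletropically to leave the C15=C16 double bond. This is the Ramberg–Bäcklund reaction in its in situ halogenation form, established for acyclic and macrocyclic dialkyl sulfones and used here as a ring contraction. The three-membered episulfone closes by a 3-exo-tet 1,3-displacement, and with it the 27-membered ring arises from the 28-membered one as C15–C16 forms across sulfur inside the existing ring, so no large-ring entropy is paid at this stage. The stereocentres at the brominated carbon of 9 and at the two ring carbons of 10 are transient and uncontrolled, and the E/Z mixture in 11 does not matter because step 6 removes the double bond. The step needs attack at the C–H bonds next to sulfur in preference to the lactone, whose carbonyl can be saponified and whose C2–H bonds are of similar acidity; this should rest on the four alpha-sulfonyl hydrogens, on the irreversible capture of the sulfonyl carbanion by bromine transfer and then ring closure, and on hydroxide held on the alumina surface in poorly solvating t-BuOH/CH2Cl2 at 0 °C. The reaction is stopped as soon as 8 is consumed to keep contact with base short.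

**Step 6**
Reactants: 11 hexacos-15-en-26-olide (E/Z mixture)
Product: 12 26-hexacosanolide (oxacycloheptacosan-2-one)
Conditions: H2 (1 atm), 10% Pd/C, EtOAc, rt
Reagents that add atoms: none
Why: Heterogeneous catalytic hydrogenation of an unhindered 1,2-disubstituted alkene converges both geometric isomers on the saturated lactone, the ester is inert, and 11 is freed of sulfur-containing residues by chromatography beforehand.

**Compound list**
1 | 15-pentadecanolide (oxacyclohexadecan-2-one) | O=C1CCCCCCCCCCCCCCO1 | starting material
2 | 15-bromopentadecanoic acid | OC(=O)CCCCCCCCCCCCCCBr | intermediate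
3 | 11-sulfanylundecan-1-ol | OCCCCCCCCCCCS | starting material
4 | 15-[(11-hydroxyundecyl)sulfanyl]pentadecanoic acid | OC(=O)CCCCCCCCCCCCCCSCCCCCCCCCCCO | intermediate
5 | 15-[(11-hydroxyundecyl)sulfanyl]pentadecanoic 2,4,6-trichlorobenzoic anhydride (not isolated) | OCCCCCCCCCCCSCCCCCCCCCCCCCCC(=O)OC(=O)c1c(Cl)cc(Cl)cc1Cl | intermediate
6 | 1-oxa-17-thiacyclooctacosan-2-one | O=C1CCCCCCCCCCCCCCSCCCCCCCCCCCO1 | intermediate
7 | 1-oxa-17-thiacyclooctacosan-2-one 17-oxide (racemic at sulfur; not isolated) | O=C1CCCCCCCCCCCCCCS(=O)CCCCCCCCCCCO1 | intermediate
8 | 1-oxa-17-thiacyclooctacosan-2-one 17,17-dioxide | O=C1CCCCCCCCCCCCCCS(=O)(=O)CCCCCCCCCCCO1 | intermediate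
9 | 16-bromo-1-oxa-17-thiacyclooctacosan-2-one 17,17-dioxide (racemic; not isolated) | O=C1CCCCCCCCCCCCCC(Br)S(=O)(=O)CCCCCCCCCCCO1 | intermediate
10 | 12-oxa-28-thiabicyclo[25.1.0]octacosan-13-one 28,28-dioxide (the 15,16-episulfone; cis/trans mixture; not isolated) | O=C1CCCCCCCCCCCCCC2C(CCCCCCCCCCO1)S2(=O)=O | intermediate
11 | hexacos-15-en-26-olide (oxacycloheptacos-16-en-2-one; E/Z mixture) | O=C1CCCCCCCCCCCCCC=CCCCCCCCCCCO1 | intermediate
12 | 26-hexacosanolide (oxacycloheptacosan-2-one; no stereocentre) | O=C1CCCCCCCCCCCCCCCCCCCCCCCCCO1 | target

**Total step count:** 6
**Longest linear sequence:** 6 steps (1 → 2 → 4 → 6 → 8 → 11 → 12); 3 enters as a purchased compound in step 2.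

**Steps most likely to fail**

Step 5. Hydroxide or tert-butoxide may open the unhindered lactone, or bromine may be transferred to the ester enolate at C2, faster than the sulfonyl carbanion is brominated and collapses. The fallback puts the halogen in before any base is present.
- It sets out from sulfide 6: N-chlorosuccinimide in CCl4 at 0 °C → rt should chlorinate one carbon next to sulfur (Pummerer-type, through the chlorosulfonium salt and thionium ion) to give 16-chloro-1-oxa-17-thiacyclooctacosan-2-one F1, together with its equally useful 18-chloro isomer.
- Without purification, mCPBA in CH2Cl2 at 0 °C should oxidise it through 16-chloro-1-oxa-17-thiacyclooctacosan-2-one 17-oxide F2 to 16-chloro-1-oxa-17-thiacyclooctacosan-2-one 17,17-dioxide F3.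
- KOC(CH3)3 (1.5–2 equiv) in THF at −78 → 0 °C should then effect the Ramberg–Bäcklund ring contraction through episulfone 10 and come back to the route at 11.
- With no halogen donor in the flask, an ester enolate formed reversibly by the alkoxide can only reprotonate, whereas the carbanion on the unhalogenated carbon next to sulfur is drained irreversibly by the 1,3-displacement; the short, cold, anhydrous exposure limits transesterification.

Step 3. Intermolecular esterification may outrun ring closure and give the diolide and oligoesters, or the long-chain hydroxy acid may dissolve too poorly for clean activation. The fallback moves ring closure from the ester oxygen to sulfur.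
- It sets out from 2 and 3: acid-catalysed esterification (TsOH·H2O cat., toluene, Dean–Stark, under N2) should acylate the hydroxyl and leave the thiol free, since thioester formation is disfavoured under these equilibrium conditions, giving 11-sulfanylundecyl 15-bromopentadecanoate F4.
- Slow addition of F4 to Cs2CO3 in degassed DMF at 50–60 °C under high dilution should close the 28-membered ring by intramolecular thiolate alkylation and come back to the route at 6; the medium is anhydrous, so the ester is not at risk.

Step 6. Traces of sulfur compounds carried over from step 5 may poison the palladium surface and stall the hydrogenation. The fallback is a metal-free reduction: it sets out from 11 and uses diimide generated from 4-methylbenzenesulfonohydrazide and NaOAc in refluxing THF/H2O, which should saturate the unhindered olefin without touching the lactone and arrive directly at 12. No new compound lies on this path.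

**Further compounds**
F1 | step 5 | 16-chloro-1-oxa-17-thiacyclooctacosan-2-one (racemic) | O=C1CCCCCCCCCCCCCC(Cl)SCCCCCCCCCCCO1
F2 | step 5 | 16-chloro-1-oxa-17-thiacyclooctacosan-2-one 17-oxide (diastereomer mixture) | O=C1CCCCCCCCCCCCCC(Cl)S(=O)CCCCCCCCCCCO1
F3 | step 5 | 16-chloro-1-oxa-17-thiacyclooctacosan-2-one 17,17-dioxide (racemic) | O=C1CCCCCCCCCCCCCC(Cl)S(=O)(=O)CCCCCCCCCCCO1
F4 | step 3 | 11-sulfanylundecyl 15-bromopentadecanoate | BrCCCCCCCCCCCCCCC(=O)OCCCCCCCCCCCS
F0 | step 6 | none | none
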